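## Retrosynthetic overview
1. Rings are lettered A to G from left to right in the SMILES. All seven are bought as oxygenated benzenes, so no ring is formed. Only the six diaryl ether C–O bonds are made, and the 18 OH groups travel as OMe until the last step.
2. The last bond made is C–O–D. It splits the chain into the trimer phenol A-B-C–OH and the tetramer bromide Br–D-E-F-G.
3. Both halves come from one bifunctional dimer with a bromide on the B/D-type ring and a free OH on the C/E-type ring. With excess ring A phenol it gives the trimer. With the F-G iodide (iodide reacts before bromide) it gives the tetramer.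
4. The dimer bond (B–O–C, identical to D–O–E) comes from a new oxidative C–O coupling. 2,3,4-Trimethoxyphenol is turned into its quinone monoketal, which is attacked next to the carbonyl by the oxygen of 4-bromo-2,6-dimethoxyphenol.
5. Order of joining: B–C and D–E (same flask), F–G, A–B, E–F, C–D, then global demethylation.

Assumption: the target has no stereocentre and no hindered axis, so it is achiral, there is no enantiomer to select, and no step needs stereocontrol.

## Route

Step 1
Reactants: 1 2,3,4-trimethoxyphenol; 2 4-bromo-2,6-dimethoxyphenol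
Product: 4 6-(4-bromo-2,6-dimethoxyphenoxy)-2,3,4-trimethoxyphenol, via quinone monoketal 3 (not isolated)
Conditions: 1, PhI(OAc)2 (1.05 equiv), MeOH, 0 °C, 30 min; evaporate, strip with toluene; then 2 (1.5 equiv), (PhO)2P(O)OH (10 mol %), 5 Å MS, toluene, 0 °C → rt
Reagents that add atoms: methanol, CO (enters 3 as the second ketal methoxy group; one of the two equivalent ketal methoxy groups leaves again)
Why: Proposed new method: acid-catalysed SN2′-type O-arylation of a fully ortho/para-blocked phenol by a para-quinone monoketal, in net terms a dehydrogenative ortho C–H aryloxylation of 1; PhI(OAc)2/MeOH gives 3 by the well-known oxidative dearomatisation of 4-methoxyphenols, the phosphoric acid ionises the ketal (directly or after reversible exchange to the mixed methyl aryl ketal) to a 4-methoxyphenoxenium/phosphate contact ion pair, and the phosphate oxygen holds the O–H of 2 and delivers its oxygen to C6, the only cationic terminus that carries hydrogen; attack at C2 or C4 is reversible because those carbons bear OMe and no hydrogen, the usual carbon-attack and [3,3] exits are closed because both ortho positions and the para position of 2 are substituted (its remaining C–H sits between OMe and Br and is deactivated), and only the C6 adduct can lose a proton and aromatise irreversibly to 4; the closest known reaction type is the acid-promoted coupling of quinone monoketals with arene or naphthol carbon nucleophiles, which gives oxygenated biaryls at the same carbon; no stereocentre is formed.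

Step 2
Reactants: 5 4-iodo-2,6-dimethoxyphenol; 6 (3,4,5-trimethoxyphenyl)boronic acid
Product: 7 5-iodo-1,3-dimethoxy-2-(3,4,5-trimethoxyphenoxy)benzene
Conditions: 6 (2 equiv), Cu(OAc)2 (2.0 equiv), pyridine (5 equiv), 4 Å MS, CH2Cl2, rt, 36 h, Ar
Reagents that add atoms: none
Why: Chan–Lam coupling, in which aryl transfer from boron to divalent copper, phenoxide binding, disproportionation to trivalent copper and C–O reductive elimination all run at room temperature, where the C–I bond is inert and di-ortho-substituted phenols are known to couple, and the second equivalent of divalent copper is the oxidant so that the oxidation-prone phenol sees no O2.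

Step 3
Reactants: 4 6-(4-bromo-2,6-dimethoxyphenoxy)-2,3,4-trimethoxyphenol; 8 2,4,6-trimethoxyphenol
Product: 9 6-[2,6-dimethoxy-4-(2,4,6-trimethoxyphenoxy)phenoxy]-2,3,4-trimethoxyphenol (trimer phenol A-B-C–OH)
Conditions: 8 (4 equiv), CuI (20 mol %), picolinic acid (40 mol %), K3PO4 (6 equiv), DMSO, 100 °C, Ar; 4 added over 4 h
Reagents that add atoms: none
Why: Ullmann-type diaryl ether synthesis with the CuI/picolinic acid system made for hindered phenols, in which the only electrophile is the unhindered C–Br of 4, and the fourfold excess and smaller bulk of the phenoxide of 8, against the ortho-aryloxy phenoxides of 4 and 9 kept dilute by slow addition, steer the coupling to 9.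

Step 4
Reactants: 4 6-(4-bromo-2,6-dimethoxyphenoxy)-2,3,4-trimethoxyphenol; 7 5-iodo-1,3-dimethoxy-2-(3,4,5-trimethoxyphenoxy)benzene
Product: 10 1-(4-bromo-2,6-dimethoxyphenoxy)-2-[3,5-dimethoxy-4-(3,4,5-trimethoxyphenoxy)phenoxy]-3,4,5-trimethoxybenzene (tetramer bromide Br–D-E-F-G)
Conditions: 7 (1.5 equiv), CuI (10 mol %), picolinic acid (20 mol %), K3PO4 (2.5 equiv), DMSO, 75 °C, Ar
Reagents that add atoms: none
Why: chemoselective Ullmann-type diaryl ether synthesis, in which monovalent copper activates a C–I bond far faster than the sterically and electronically equivalent C–Br bond, so with iodide 7 in excess the phenoxide of 4 is arylated by 7 only and the bromide is kept for step 5.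

Step 5
Reactants: 9 trimer phenol A-B-C–OH; 10 tetramer bromide Br–D-E-F-G
Product: 11 octadeca-O-methyl ether of the target (rings A to G joined as in 12, all 18 OH as OMe)
Conditions: 9 (1.2 equiv), CuI (30 mol %), picolinic acid (60 mol %), K3PO4 (3 equiv), DMSO, 110 °C, 48 h, Ar
Reagents that add atoms: none
Why: Ullmann-type diaryl ether synthesis between the single remaining phenol and the single remaining aryl bromide, whose carbon has two ortho hydrogens, so there is no selectivity question and aryl methyl and diaryl ethers are inert to the conditions.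

Step 6
Reactants: 11 octadeca-O-methyl ether of the target
Product: 12 CNP0292517.0 (target)
Conditions: BBr3 (45 equiv), CH2Cl2, −78 °C → rt, 36 h, Ar; then H2O, 0 °C; EtOAc extraction, Sephadex LH-20 (degassed MeOH)
Reagents that add atoms: none
Why: Lewis-acid aryl methyl ether cleavage, in which BBr3 binds each OMe oxygen and bromide removes the methyl group by SN2, whereas the diaryl ether oxygens carry no sp3 carbon and cannot be cleaved this way, and hydrolysis of the boron aryloxides frees all 18 phenols without creating any stereocentre.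

## Compound list
1 | 2,3,4-trimethoxyphenol | COc1ccc(O)c(OC)c1OC | starting material
2 | 4-bromo-2,6-dimethoxyphenol | COc1cc(Br)cc(OC)c1O | starting material
3 | 2,3,4,4-tetramethoxycyclohexa-2,5-dien-1-one (quinone monoketal) | COC1=C(OC)C(OC)(OC)C=CC1=O | intermediate
4 | 6-(4-bromo-2,6-dimethoxyphenoxy)-2,3,4-trimethoxyphenol | COc1cc(Br)cc(OC)c1Oc1cc(OC)c(OC)c(OC)c1O | intermediate
5 | 4-iodo-2,6-dimethoxyphenol | COc1cc(I)cc(OC)c1O | starting material
6 | (3,4,5-trimethoxyphenyl)boronic acid | COc1cc(B(O)O)cc(OC)c1OC | starting material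
7 | 5-iodo-1,3-dimethoxy-2-(3,4,5-trimethoxyphenoxy)benzene | COc1cc(I)cc(OC)c1Oc1cc(OC)c(OC)c(OC)c1 | intermediate
8 | 2,4,6-trimethoxyphenol | COc1cc(OC)c(O)c(OC)c1 | starting material
9 | 6-[2,6-dimethoxy-4-(2,4,6-trimethoxyphenoxy)phenoxy]-2,3,4-trimethoxyphenol | COc1cc(OC)c(Oc2cc(OC)c(Oc3cc(OC)c(OC)c(OC)c3O)c(OC)c2)c(OC)c1 | intermediate
10 | 1-(4-bromo-2,6-dimethoxyphenoxy)-2-[3,5-dimethoxy-4-(3,4,5-trimethoxyphenoxy)phenoxy]-3,4,5-trimethoxybenzene | COc1cc(Br)cc(OC)c1Oc1cc(OC)c(OC)c(OC)c1Oc1cc(OC)c(Oc2cc(OC)c(OC)c(OC)c2)c(OC)c1 | intermediate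
11 | octadeca-O-methyl ether of the target | COc1cc(OC)c(Oc2cc(OC)c(Oc3cc(OC)c(OC)c(OC)c3Oc3cc(OC)c(Oc4cc(OC)c(OC)c(OC)c4Oc4cc(OC)c(Oc5cc(OC)c(OC)c(OC)c5)c(OC)c4)c(OC)c3)c(OC)c2)c(OC)c1 | intermediate
12 | CNP0292517.0, heptameric all-ether phlorotannin (A 2,4,6-trihydroxyphenyl; B, D, F 2,6-dihydroxy-1,4-phenylene; C, E 3,4,5-trihydroxy-1,2-phenylene; G 3,4,5-trihydroxyphenyl), achiral | Oc1cc(O)c(Oc2cc(O)c(Oc3cc(O)c(O)c(O)c3Oc3cc(O)c(Oc4cc(O)c(O)c(O)c4Oc4cc(O)c(Oc5cc(O)c(O)c(O)c5)c(O)c4)c(O)c3)c(O)c2)c(O)c1 | target

## Count and risks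
Total step count: 6.
Longest linear sequence: 4 (steps 1, 3, 5, 6 or steps 2, 4, 5, 6).

Three steps most likely to fail:

(a) Step 1, the new reaction.
- **Failure modes:** Friedel–Crafts attack by C3 of 2 in place of its oxygen, hydrolysis of 3 to 2,3-dimethoxybenzoquinone, or redox exchange between 2 and 3.
- **Fallback:** it uses known chemistry only, sets out from 2 and 6, and comes back to the route at 4. It costs two more steps.
- Chan–Lam coupling of 2 with 6 (Cu(OAc)2, pyridine, 4 Å MS, CH2Cl2, rt) gives 5-bromo-1,3-dimethoxy-2-(3,4,5-trimethoxyphenoxy)benzene F1.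
- Vilsmeier–Haack formylation (POCl3, DMF, 70 °C) goes to the ring activated by three ortho/para oxygens, next to the aryloxy group. It gives 6-(4-bromo-2,6-dimethoxyphenoxy)-2,3,4-trimethoxybenzaldehyde F2.
- Baeyer–Villiger oxidation (mCPBA, CH2Cl2, 0 °C) gives 6-(4-bromo-2,6-dimethoxyphenoxy)-2,3,4-trimethoxyphenyl formate F3. K2CO3 in MeOH then frees 4.

(b) Step 5, the union of two large fragments.
- **Failure modes:** the phenol is doubly ortho-substituted and the bromide is electron-rich, so low conversion and loss of bromine by reduction are the risks.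
- **Fallback:** it sets out from 10 and comes back at 11. It replaces thermal C–Br activation by aryl transfer from boron at room temperature.
- Bromine–lithium exchange of 10 (n-BuLi, THF, −78 °C), quench with B(OiPr)3 and mild acidic work-up gives {4-[2-[3,5-dimethoxy-4-(3,4,5-trimethoxyphenoxy)phenoxy]-3,4,5-trimethoxyphenoxy]-3,5-dimethoxyphenyl}boronic acid F4.
- F4 is joined to 9 by Chan–Lam coupling (Cu(OAc)2, pyridine, 4 Å MS, CH2Cl2, rt) to give 11.

(c) Step 6, the eighteenfold demethylation.
- **Failure modes:** isolation of a very polar, air-sensitive polyphenol from boron salts and from partly methylated congeners.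
- **Fallback:** it sets out from 11 and comes back at 12. It is a derivatise, purify and release sequence.
- After the BBr3 treatment and quench, the crude polyphenol is not purified. It is peracetylated at once (Ac2O, pyridine, rt, Ar) to the octadecaacetate of the target F5.
- F5 is stable in air and can be freed from under-demethylated material on silica gel.
- Acid methanolysis (1.25 M HCl in degassed MeOH, 40 °C, Ar) followed by evaporation then gives pure 12.

Further compounds
F1 | step 1 | 5-bromo-1,3-dimethoxy-2-(3,4,5-trimethoxyphenoxy)benzene | COc1cc(Br)cc(OC)c1Oc1cc(OC)c(OC)c(OC)c1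
F2 | step 1 | 6-(4-bromo-2,6-dimethoxyphenoxy)-2,3,4-trimethoxybenzaldehyde | COc1cc(Br)cc(OC)c1Oc1cc(OC)c(OC)c(OC)c1C=O
F3 | step 1 | 6-(4-bromo-2,6-dimethoxyphenoxy)-2,3,4-trimethoxyphenyl formate | COc1cc(Br)cc(OC)c1Oc1cc(OC)c(OC)c(OC)c1OC=O
F4 | step 5 | {4-[2-[3,5-dimethoxy-4-(3,4,5-trimethoxyphenoxy)phenoxy]-3,4,5-trimethoxyphenoxy]-3,5-dimethoxyphenyl}boronic acid | COc1cc(B(O)O)cc(OC)c1Oc1cc(OC)c(OC)c(OC)c1Oc1cc(OC)c(Oc2cc(OC)c(OC)c(OC)c2)c(OC)c1
F5 | step 6 | octadecaacetate of the target | CC(=O)Oc1cc(OC(C)=O)c(Oc2cc(OC(C)=O)c(Oc3cc(OC(C)=O)c(OC(C)=O)c(OC(C)=O)c3Oc3cc(OC(C)=O)c(Oc4cc(OC(C)=O)c(OC(C)=O)c(OC(C)=O)c4Oc4cc(OC(C)=O)c(Oc5cc(OC(C)=O)c(OC(C)=O)c(OC(C)=O)c5)c(OC(C)=O)c4)c(OC(C)=O)c3)c(OC(C)=O)c2)c(OC(C)=O)c1
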